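The amounts were the same in Monday's, Tuesday's, Wednesday's and Sunday's flasks, 0.30 M of substrate, 0.750 M of first nucleophile and 0.150 M of second nucleophile; these flasks differed in how the substrate went in and how hot it was.

| flask | substrate | first nucleophile | second nucleophile | temperature | remark | time |
|---|---|---|---|---|---|---|
| alder | 0.30 M | 0.75 M | 0.15 M | 95 °C | run made earlier |  |
| cedar | 0.30 M | 0.75 M | 0.21 M | 106 °C | run made earlier |  |
| maple | 0.30 M | 0.75 M | 0.33 M | 95 °C | run made earlier |  |
| oak | 0.60 M | 0.75 M | 0.15 M | 106 °C | run made earlier |  |
| Monday's | 0.30 M | 0.750 M | 0.150 M |  | everything together at the start at 60 °C, warmed to 100 °C at 30 min | 50 min |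
| Wednesday's | 0.30 M (fed, over 30 min) | 0.750 M | 0.150 M | 100 °C | all else is in the flask from the start; the feed brings no volume worth counting | 50 min |
| Tuesday's | 0.30 M (fed, over 30 min) | 0.750 M | 0.150 M |  | the addition at 60 °C, then warmed to 100 °C; the feed brings no volume worth counting | 50 min |
| Sunday's | 0.30 M | 0.750 M | 0.150 M | 100 °C | everything together at the start | 50 min |

| run | time / min | target / % | other capture product / % | substrate / % |
|---|---|---|---|---|
| alder | 2.50 | 28.3 | 1.0 | 35.3 |
| alder | 6.00 | 38.0 | 0.9 | 7.3 |
| alder | 12.0 | 38.5 | 3.3 | 0 |
| alder | 30.0 | 39.1 | 1.9 | 0 |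
| cedar | 8.00 | 33.9 | 5.0 | 0 |
| cedar | 20.0 | 34.4 | 3.0 | 2.5 |
| cedar | 40.0 | 34.8 | 5.3 | 0 |
| cedar | 60.0 | 34.5 | 4.2 | 0.6 |
| maple | 15.0 | 39.1 | 7.2 | 2.2 |
| maple | 30.0 | 38.2 | 5.6 | 0 |
| maple | 50.0 | 36.3 | 6.5 | 1.4 |
| maple | 60.0 | 39.3 | 4.1 | 1.2 |
| oak | 5.00 | 32.6 | 2.6 | 1.5 |
| oak | 12.0 | 32.0 | 0.9 | 1.2 |
| oak | 25.0 | 31.4 | 3.4 | 1.3 |
| oak | 60.0 | 31.2 | 1.7 | 1.1 |

(scatter of a reading: 1 percentage point)

- the flask with the highest share of target in target plus other capture product ("all alike" if they lie within 1.5 percentage points) (Monday's / Wednesday's / Tuesday's / Sunday's / all alike)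
- share of target in target plus other capture product at the end, Monday's
- share of target in target plus other capture product at the end, Wednesday's
- share of target in target plus other capture product at the end, Tuesday's
- share of target in target plus other capture product at the end, Sunday's

- the numbers in the tables scatter by 1 percentage point (one standard deviation)

From the runs I took a selectivity factor: other capture product over target, multiplied by charged [first nucleophile] over charged [second nucleophile]. Summed over the readings of each run, with their scatter, I read 0.348 in maple at 95 °C and 0.454 in cedar at 106 °C, so I took their mean, 0.401, as my estimate for 100 °C. Multiplied by 0.150 M, it gave 0.0602 M, the crossing concentration: the [first nucleophile] at which, with [second nucleophile] held at its charge, both nucleophiles capture equally. The target's share is then [first nucleophile] over [first nucleophile] plus the crossing, which at the charge is 92.6 %.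

I then turned the question round. For a flask to stand 1.5 percentage points below that share, capture would have to happen at a [first nucleophile] of 0.614 M. Alder had 7.3 % of its substrate left at 6.00 min, but a feed stretches the supply over 30 min, and no run has a reading of [first nucleophile]. So my test for Wednesday's flask was whether it stayed above 0.614 M through the feed, and I had no reading of [first nucleophile] to hold against that.

The forecast gave all alike, with 94.8 % for Monday's, 93.5 % for Wednesday's, 94.5 % for Tuesday's and 93.5 % for Sunday's: “Oak shows no substrate-concentration effect on this ratio, so feeding should hardly change the share.”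

The flasks gave 94.7 % for Monday's, 68.2 % for Wednesday's, 93.2 % for Tuesday's and 92.9 % for Sunday's, so Monday's stood highest.

    first nucleophile → decomposed reagent (k = 0.141 /min, Ea = 95.0 kJ/mol)
    2 first nucleophile → homo dimer (k = 0.0880 /M/min, Ea = 75.0 kJ/mol)
    substrate → intermediate (k = 0.645 /min, Ea = 96.0 kJ/mol)
    second nucleophile + intermediate → other capture product (k = 10.1 /M/min, Ea = 79.0 kJ/mol)
    first nucleophile + intermediate → target (k = 40.3 /M/min, Ea = 52.0 kJ/mol)
    intermediate → solvolysis product (k = 32.0 /min, Ea = 85.0 kJ/mol)
    (constants at 100 °C)

Put into the same reckoning, Wednesday's 68.2 % corresponds to an average [first nucleophile] during capture of 0.129 M, lower than 0.614 M but higher than the crossing. A neighbour of Monday's charged with 1.3 M of first nucleophile reckons to 95.6 % from its charge and the crossing concentration estimated for 100 °C, and that neighbour flask gave 96.3 %, with 43.3 % solvolysis product.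

The numbers in the tables stem from a simulated flask for an exercise, noise included.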